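**Plan**
- Retrosynthesis: after removal of two phenol silyl ethers, the C3–C4 bond is cut, which opens ring C to a racemic benzylic chloride tethered to a ring A acid chloride. The O1–C2 ether bond (phenoxide plus α-bromoketone) is cut next, and the ring B aryl–prenyl bond last.
- Enabling feature: C3 is a tertiary benzylic carbon on the donor-substituted ring B and is bonded directly to the C4 aryl ketone carbonyl of ring A, so this bond can be made from an acyl electrophile and a secondary benzylic radical.
- Forward: rings A and B are bought intact. Prenyl is attached to ring B, the rings are joined through O1–C2, the ketone is reduced, both hydroxyls become chlorides, and ring C is closed last at C3–C4.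
- Stereochemistry: the only stereocentre (3S) is set in that ring closure, from racemic chloride, by NiCl2·glyme with a chiral bis(oxazoline). The single later step is non-basic, so C3 should not epimerise.

Key step: step 9

Remark: the sense of induction of the bis(oxazoline) ligand in the ring closure cannot be derived from intermolecular precedent; (R,R)-Ph-BOX, 2,2'-(propane-2,2-diyl)bis[(4R)-4-phenyl-4,5-dihydrooxazole], is written, and its (S,S) antipode is to be used instead if the 3R ketone predominates.

Step 1
Reactants: 1 2,4-dihydroxybenzoic acid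
Product: 2 allyl 2,4-dihydroxybenzoate
Conditions: allyl bromide (1.05 equiv), KHCO3, DMF, 40 °C
Reagents that add atoms: allyl bromide, C=CCBr
Why: Carboxylate O-alkylation (SN2), in which hydrogen carbonate deprotonates only the carboxylic acid so that both phenols stay free; the allyl ester is chosen because it can later be removed without hydroxide, which would attack aryl silyl ethers.

Step 2
Reactants: 2 allyl 2,4-dihydroxybenzoate
Product: 3 allyl 2-hydroxy-4-(triisopropylsilyloxy)benzoate
Conditions: TIPSCl (1.05 equiv), imidazole, CH2Cl2, 0 °C to rt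
Reagents that add atoms: triisopropylsilyl chloride (TIPSCl), CC(C)[Si](Cl)(C(C)C)C(C)C
Why: Selective phenol silylation, because the 2-hydroxyl is hydrogen-bonded to and flanked by the ester carbonyl, so the bulky silyl chloride should take only the 4-hydroxyl.

Step 3
Reactants: 4 1-(5-bromo-2-hydroxy-4-methoxyphenyl)ethan-1-one; 5 prenylboronic acid pinacol ester
Product: 6 1-[2-hydroxy-4-methoxy-5-(3-methylbut-2-en-1-yl)phenyl]ethan-1-one
Conditions: Pd(OAc)2 (2 mol %), t-BuXPhos (4 mol %), K3PO4 (aq), THF, 40 °C
Reagents that add atoms: none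
Why: Ligand-controlled Suzuki–Miyaura allylation, in which the bulky di-tert-butylbiarylphosphine should let the allyl palladium intermediate settle as the unhindered primary σ-allyl form before reductive elimination, giving the linear prenyl arene; the methyl ketone is inert to the allylboronate and the chelated phenol is tolerated.

Step 4
Reactants: 6 1-[2-hydroxy-4-methoxy-5-(3-methylbut-2-en-1-yl)phenyl]ethan-1-one
Product: 8 2-bromo-1-[4-methoxy-5-(3-methylbut-2-en-1-yl)-2-(triisopropylsilyloxy)phenyl]ethan-1-one, via bis-silylated enol ether 7 (not isolated)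
Conditions: TIPSOTf (2.4 equiv), Et3N, CH2Cl2, 0 °C to rt; NaHCO3 wash, solvent exchange; then NBS (1.0 equiv), THF, −78 to −20 °C
Reagents that add atoms: triisopropylsilyl trifluoromethanesulfonate (TIPSOTf), CC(C)[Si](OS(=O)(=O)C(F)(F)F)(C(C)C)C(C)C; N-bromosuccinimide (NBS), O=C1CCC(=O)N1Br
Why: Phenol silylation and soft enolisation of the methyl ketone by silyl triflate and amine, then electrophilic α-bromination of the silyl enol ether, which is far more nucleophilic than the prenyl alkene or the arene, so NBS at low temperature should brominate only the α-carbon while the aryl silyl ether stays as the ring B protecting group.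

Step 5
Reactants: 3 allyl 2-hydroxy-4-(triisopropylsilyloxy)benzoate; 8 2-bromo-1-[4-methoxy-5-(3-methylbut-2-en-1-yl)-2-(triisopropylsilyloxy)phenyl]ethan-1-one
Product: 9 allyl 2-{2-[4-methoxy-5-(3-methylbut-2-en-1-yl)-2-(triisopropylsilyloxy)phenyl]-2-oxoethoxy}-4-(triisopropylsilyloxy)benzoate
Conditions: K2CO3, acetone, rt
Reagents that add atoms: none
Why: Williamson ether synthesis, in which the salicylate phenoxide displaces the activated primary bromide of the α-bromoketone and fixes the O1–C2 bond with unambiguous regiochemistry; carbonate in acetone at room temperature should spare both aryl silyl ethers and is too weak to start a Dieckmann-type closure onto the ester.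

Step 6
Reactants: 9 allyl 2-{2-[4-methoxy-5-(3-methylbut-2-en-1-yl)-2-(triisopropylsilyloxy)phenyl]-2-oxoethoxy}-4-(triisopropylsilyloxy)benzoate
Product: 10 2-{2-[4-methoxy-5-(3-methylbut-2-en-1-yl)-2-(triisopropylsilyloxy)phenyl]-2-oxoethoxy}-4-(triisopropylsilyloxy)benzoic acid
Conditions: Pd(PPh3)4 (3 mol %), morpholine, THF, rt; pH 4 buffer work-up
Reagents that add atoms: none
Why: Tsuji–Trost deallylation, in which zerovalent palladium ionises the allyl ester to a π-allyl complex that morpholine intercepts, freeing the acid under near-neutral conditions that the aryl silyl ethers, the prenyl group and the aryloxy ketone should tolerate.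

Step 7
Reactants: 10 2-{2-[4-methoxy-5-(3-methylbut-2-en-1-yl)-2-(triisopropylsilyloxy)phenyl]-2-oxoethoxy}-4-(triisopropylsilyloxy)benzoic acid
Product: 11 rac-2-{2-hydroxy-2-[4-methoxy-5-(3-methylbut-2-en-1-yl)-2-(triisopropylsilyloxy)phenyl]ethoxy}-4-(triisopropylsilyloxy)benzoic acid
Conditions: NaBH4 (3 equiv), THF/MeOH, 0 °C; pH 4–5 phosphate buffer work-up
Reagents that add atoms: none
Why: Borohydride reduction of the aryl ketone beside the inert carboxylate (which cannot lactonise under these conditions) gives the benzylic alcohol; the carbinol stereocentre forms without control and is deliberately racemic because the later coupling is stereoconvergent.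

Step 8
Reactants: 11 rac-2-{2-hydroxy-2-[4-methoxy-5-(3-methylbut-2-en-1-yl)-2-(triisopropylsilyloxy)phenyl]ethoxy}-4-(triisopropylsilyloxy)benzoic acid
Product: 12 rac-2-{2-chloro-2-[4-methoxy-5-(3-methylbut-2-en-1-yl)-2-(triisopropylsilyloxy)phenyl]ethoxy}-4-(triisopropylsilyloxy)benzoyl chloride
Conditions: SOCl2 (3 equiv), DMF (cat.), CH2Cl2, 0 °C to rt; evaporation with toluene, used crude at once
Reagents that add atoms: thionyl chloride, O=S(Cl)Cl
Why: Deoxychlorination through the benzylic chlorosulfite and Vilsmeier-catalysed acid chloride formation with one reagent, in which the alcohol is consumed first (forestalling seven-membered lactonisation), all by-products are gases, and the chloride-bearing carbon stays racemic.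

Step 9
Reactants: 12 rac-2-{2-chloro-2-[4-methoxy-5-(3-methylbut-2-en-1-yl)-2-(triisopropylsilyloxy)phenyl]ethoxy}-4-(triisopropylsilyloxy)benzoyl chloride
Product: 13 (3S)-3-[4-methoxy-5-(3-methylbut-2-en-1-yl)-2-(triisopropylsilyloxy)phenyl]-7-(triisopropylsilyloxy)-2,3-dihydro-4H-chromen-4-one
Conditions: NiCl2·glyme (10 mol %), (R,R)-Ph-BOX (22 mol %), Mn powder (3 equiv), 2,6-dimethylbenzoic acid (0.75 equiv), 3 Å MS, DMA/THF (3:7), 20 °C, slow addition of 12 (final 0.01 M)
Reagents that add atoms: none
Why: Proposed new method: Mn reduces the bis(oxazoline)-ligated NiCl2 to zerovalent nickel, which inserts into the aroyl C–Cl bond to give a divalent acyl nickel chloride, while chlorine abstraction by a monovalent nickel species converts either enantiomer of the benzylic chloride into the same planar C3 radical; capture of that radical by the tethered acyl nickel gives a trivalent acyl(benzyl)nickel species, and reductive elimination forms C3–C4. The closest known reaction type is the intermolecular enantioconvergent reductive coupling of acid chlorides with racemic secondary benzylic chlorides under NiCl2·glyme, a chiral bis(oxazoline) and Mn, which has not been run as a ring closure, with an aroyl chloride, or with a β-aryloxy benzylic chloride. Ring C closes as a six-membered ring by reductive elimination from a seven-membered nickelacycle (nickel, C4, C4a, C8a, O1, C2, C3) and not by radical addition to the carbonyl group. The 3S configuration is set under catalyst control by the (R,R)-Ph-BOX ligand on nickel at radical capture and reductive elimination, so both enantiomers of 12 should converge on one enantiomer of 13. The step needs ring closure to outrun intermolecular coupling, benzylic dimerisation and loss of the β-aryloxide or a β-hydride from a benzylic nickel species; the short, rigid ortho-aryloxy tether, high dilution, the faster oxidative addition of the aroyl chloride and the stabilisation of the radical by the 2-silyloxy-4-methoxyphenyl ring should secure this. The base-free medium at 20 °C and the flanking ortho-silyloxy group should keep the new α-aryl ketone from enolising.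

Step 10
Reactants: 13 (3S)-3-[4-methoxy-5-(3-methylbut-2-en-1-yl)-2-(triisopropylsilyloxy)phenyl]-7-(triisopropylsilyloxy)-2,3-dihydro-4H-chromen-4-one
Product: 14 (3S)-7-hydroxy-3-[2-hydroxy-4-methoxy-5-(3-methylbut-2-en-1-yl)phenyl]-2,3-dihydro-4H-chromen-4-one (CNP0227207.1)
Conditions: HF·pyridine, excess pyridine, THF, 0 °C to rt
Reagents that add atoms: none
Why: Fluoride-driven cleavage of both aryl silyl ethers (Si–F bond formation) in a pyridine-buffered, weakly acidic medium that should neither enolise the α-aryl ketone, so C3 keeps its S configuration, nor add HF to the prenyl alkene.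

**Compound list**
1 | 2,4-dihydroxybenzoic acid | O=C(O)c1ccc(O)cc1O | starting material
2 | allyl 2,4-dihydroxybenzoate | C=CCOC(=O)c1ccc(O)cc1O | intermediate
3 | allyl 2-hydroxy-4-(triisopropylsilyloxy)benzoate | C=CCOC(=O)c1ccc(O[Si](C(C)C)(C(C)C)C(C)C)cc1O | intermediate
4 | 1-(5-bromo-2-hydroxy-4-methoxyphenyl)ethan-1-one | CC(=O)c1cc(Br)c(OC)cc1O | starting material
5 | prenylboronic acid pinacol ester, 4,4,5,5-tetramethyl-2-(3-methylbut-2-en-1-yl)-1,3,2-dioxaborolane | CC(C)=CCB1OC(C)(C)C(C)(C)O1 | starting material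
6 | 1-[2-hydroxy-4-methoxy-5-(3-methylbut-2-en-1-yl)phenyl]ethan-1-one | CC(=O)c1cc(CC=C(C)C)c(OC)cc1O | intermediate
7 | triisopropyl({1-[4-methoxy-5-(3-methylbut-2-en-1-yl)-2-(triisopropylsilyloxy)phenyl]ethenyl}oxy)silane (bis-silylated enol ether) | C=C(O[Si](C(C)C)(C(C)C)C(C)C)c1cc(CC=C(C)C)c(OC)cc1O[Si](C(C)C)(C(C)C)C(C)C | intermediate
8 | 2-bromo-1-[4-methoxy-5-(3-methylbut-2-en-1-yl)-2-(triisopropylsilyloxy)phenyl]ethan-1-one | O=C(CBr)c1cc(CC=C(C)C)c(OC)cc1O[Si](C(C)C)(C(C)C)C(C)C | intermediate
9 | allyl 2-{2-[4-methoxy-5-(3-methylbut-2-en-1-yl)-2-(triisopropylsilyloxy)phenyl]-2-oxoethoxy}-4-(triisopropylsilyloxy)benzoate | C=CCOC(=O)c1ccc(O[Si](C(C)C)(C(C)C)C(C)C)cc1OCC(=O)c1cc(CC=C(C)C)c(OC)cc1O[Si](C(C)C)(C(C)C)C(C)C | intermediate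
10 | 2-{2-[4-methoxy-5-(3-methylbut-2-en-1-yl)-2-(triisopropylsilyloxy)phenyl]-2-oxoethoxy}-4-(triisopropylsilyloxy)benzoic acid | O=C(O)c1ccc(O[Si](C(C)C)(C(C)C)C(C)C)cc1OCC(=O)c1cc(CC=C(C)C)c(OC)cc1O[Si](C(C)C)(C(C)C)C(C)C | intermediate
11 | rac-2-{2-hydroxy-2-[4-methoxy-5-(3-methylbut-2-en-1-yl)-2-(triisopropylsilyloxy)phenyl]ethoxy}-4-(triisopropylsilyloxy)benzoic acid | O=C(O)c1ccc(O[Si](C(C)C)(C(C)C)C(C)C)cc1OCC(O)c1cc(CC=C(C)C)c(OC)cc1O[Si](C(C)C)(C(C)C)C(C)C | intermediate
12 | rac-2-{2-chloro-2-[4-methoxy-5-(3-methylbut-2-en-1-yl)-2-(triisopropylsilyloxy)phenyl]ethoxy}-4-(triisopropylsilyloxy)benzoyl chloride | O=C(Cl)c1ccc(O[Si](C(C)C)(C(C)C)C(C)C)cc1OCC(Cl)c1cc(CC=C(C)C)c(OC)cc1O[Si](C(C)C)(C(C)C)C(C)C | intermediate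
13 | (3S)-3-[4-methoxy-5-(3-methylbut-2-en-1-yl)-2-(triisopropylsilyloxy)phenyl]-7-(triisopropylsilyloxy)-2,3-dihydro-4H-chromen-4-one | COc1cc(O[Si](C(C)C)(C(C)C)C(C)C)c([C@H]2COc3cc(O[Si](C(C)C)(C(C)C)C(C)C)ccc3C2=O)cc1CC=C(C)C | intermediate
14 | (3S)-7-hydroxy-3-[2-hydroxy-4-methoxy-5-(3-methylbut-2-en-1-yl)phenyl]-2,3-dihydro-4H-chromen-4-one (CNP0227207.1) | COc1cc(O)c([C@H]2COc3cc(O)ccc3C2=O)cc1CC=C(C)C | target

**Step count**
Total: 10 steps. Longest linear sequence: 8 steps (from 4 through steps 3–10; equally from 1 through steps 1, 2 and 5–10).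

**Steps most likely to fail**

1. Step 9. What may go wrong:
- The benzylic nickel or radical intermediate carries a β-aryloxy group and β-hydrogens, so expulsion of the ring A phenoxide or β-hydride loss may outrun reductive elimination.
- Benzylic radicals may dimerise, and aroyl nickel species may homocouple.
- The hindered ortho-silyloxy group may slow radical capture.
- Facial discrimination at capture may be insufficient.

Fallback, using known reaction types only; it sets out from 8 and returns at 13:
- Commercial 2,4-dihydroxybenzaldehyde is silylated at the 4-hydroxyl (TIPSCl, imidazole, CH2Cl2) to give 2-hydroxy-4-(triisopropylsilyloxy)benzaldehyde F1.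
- F1 is alkylated with 8 (K2CO3, acetone, 0 °C to rt, stopped before Rap–Stoermer condensation sets in) to give the keto aldehyde 2-{2-[4-methoxy-5-(3-methylbut-2-en-1-yl)-2-(triisopropylsilyloxy)phenyl]-2-oxoethoxy}-4-(triisopropylsilyloxy)benzaldehyde F2.
- An achiral triazolium carbene precatalyst (2-pentafluorophenyl-6,7-dihydro-5H-pyrrolo[2,1-c][1,2,4]triazolium tetrafluoroborate, Et3N, toluene, rt) should close ring C by intramolecular aldehyde–ketone benzoin addition. This forms the same C3–C4 bond and gives rac-3-hydroxy-3-[4-methoxy-5-(3-methylbut-2-en-1-yl)-2-(triisopropylsilyloxy)phenyl]-7-(triisopropylsilyloxy)-2,3-dihydro-4H-chromen-4-one F3.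
- Dehydration with methyl N-(triethylammoniosulfonyl)carbamate (Burgess reagent, THF, 50 °C) should give the isoflavone 3-[4-methoxy-5-(3-methylbut-2-en-1-yl)-2-(triisopropylsilyloxy)phenyl]-7-(triisopropylsilyloxy)-4H-chromen-4-one F4.
- Asymmetric transfer hydrogenation under dynamic kinetic resolution, a reaction established for isoflavones (RuCl[(S,S)-TsDPEN](p-cymene) or its antipode, whichever gives the 3S series, HCO2H/Et3N, EtOAc, 40 °C), should deliver the cis alcohol (3S,4S)-3-[4-methoxy-5-(3-methylbut-2-en-1-yl)-2-(triisopropylsilyloxy)phenyl]-7-(triisopropylsilyloxy)-3,4-dihydro-2H-chromen-4-ol F5.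
- Dess–Martin periodinane (NaHCO3, CH2Cl2, 0 °C) should then oxidise the carbinol to the ketone without touching C3, which gives 13.

2. Step 8. What may go wrong:
- The electron-rich benzylic chlorosulfite or chloride may ionise in the HCl-containing medium and lose a proton to form the aryl enol ether.
- HCl may add across the prenyl double bond.
- If acid activation runs ahead of the alcohol, the molecule may close to the seven-membered lactone.

Fallback; it sets out from 11 and returns at 12:
- The acid is first masked (TBSCl 1.05 equiv, Et3N, CH2Cl2, 0 °C; the carboxylate is silylated much faster than the hindered secondary alcohol) to give tert-butyldimethylsilyl rac-2-{2-hydroxy-2-[4-methoxy-5-(3-methylbut-2-en-1-yl)-2-(triisopropylsilyloxy)phenyl]ethoxy}-4-(triisopropylsilyloxy)benzoate F6.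
- The benzylic hydroxyl is then exchanged for chloride under neutral conditions with 1-chloro-N,N,2-trimethylprop-1-en-1-amine (CH2Cl2, 0 °C) to give tert-butyldimethylsilyl rac-2-{2-chloro-2-[4-methoxy-5-(3-methylbut-2-en-1-yl)-2-(triisopropylsilyloxy)phenyl]ethoxy}-4-(triisopropylsilyloxy)benzoate F7.
- Oxalyl chloride with catalytic DMF (CH2Cl2, 0 °C to rt) finally converts the silyl ester directly into the acid chloride with loss of volatile TBSCl. This gives 12 without free HCl and without the acid and the alcohol ever being activated together.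

3. Step 3. What may go wrong:
- Allyl transposition at palladium (γ-coupling) may lead to the reverse-prenyl (1,1-dimethylallyl) isomer.
- The boronate may protodeboronate on the slow, electron-rich aryl bromide.

Fallback; it sets out from 4 and returns at 6:
- Suzuki–Miyaura coupling with allylboronic acid pinacol ester (PdCl2(dppf), K3PO4, THF/H2O, 65 °C), for which α- and γ-coupling give the same product, should give 1-[2-hydroxy-4-methoxy-5-(prop-2-en-1-yl)phenyl]ethan-1-one F8.
- Cross-metathesis with excess 2-methyl-2-butene (second-generation Grubbs catalyst, CH2Cl2, 40 °C) then converts allyl into prenyl, which gives 6.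

**Further compounds**
F1 | step 9 | 2-hydroxy-4-(triisopropylsilyloxy)benzaldehyde | O=Cc1ccc(O[Si](C(C)C)(C(C)C)C(C)C)cc1O
F2 | step 9 | 2-{2-[4-methoxy-5-(3-methylbut-2-en-1-yl)-2-(triisopropylsilyloxy)phenyl]-2-oxoethoxy}-4-(triisopropylsilyloxy)benzaldehyde | O=Cc1ccc(O[Si](C(C)C)(C(C)C)C(C)C)cc1OCC(=O)c1cc(CC=C(C)C)c(OC)cc1O[Si](C(C)C)(C(C)C)C(C)C
F3 | step 9 | rac-3-hydroxy-3-[4-methoxy-5-(3-methylbut-2-en-1-yl)-2-(triisopropylsilyloxy)phenyl]-7-(triisopropylsilyloxy)-2,3-dihydro-4H-chromen-4-one | COc1cc(O[Si](C(C)C)(C(C)C)C(C)C)c(C2(O)COc3cc(O[Si](C(C)C)(C(C)C)C(C)C)ccc3C2=O)cc1CC=C(C)C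
F4 | step 9 | 3-[4-methoxy-5-(3-methylbut-2-en-1-yl)-2-(triisopropylsilyloxy)phenyl]-7-(triisopropylsilyloxy)-4H-chromen-4-one | COc1cc(O[Si](C(C)C)(C(C)C)C(C)C)c(-c2coc3cc(O[Si](C(C)C)(C(C)C)C(C)C)ccc3c2=O)cc1CC=C(C)C
F5 | step 9 | (3S,4S)-3-[4-methoxy-5-(3-methylbut-2-en-1-yl)-2-(triisopropylsilyloxy)phenyl]-7-(triisopropylsilyloxy)-3,4-dihydro-2H-chromen-4-ol | COc1cc(O[Si](C(C)C)(C(C)C)C(C)C)c([C@H]2COc3cc(O[Si](C(C)C)(C(C)C)C(C)C)ccc3[C@H]2O)cc1CC=C(C)C
F6 | step 8 | tert-butyldimethylsilyl rac-2-{2-hydroxy-2-[4-methoxy-5-(3-methylbut-2-en-1-yl)-2-(triisopropylsilyloxy)phenyl]ethoxy}-4-(triisopropylsilyloxy)benzoate | CC(C)(C)[Si](C)(C)OC(=O)c1ccc(O[Si](C(C)C)(C(C)C)C(C)C)cc1OCC(O)c1cc(CC=C(C)C)c(OC)cc1O[Si](C(C)C)(C(C)C)C(C)C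
F7 | step 8 | tert-butyldimethylsilyl rac-2-{2-chloro-2-[4-methoxy-5-(3-methylbut-2-en-1-yl)-2-(triisopropylsilyloxy)phenyl]ethoxy}-4-(triisopropylsilyloxy)benzoate | CC(C)(C)[Si](C)(C)OC(=O)c1ccc(O[Si](C(C)C)(C(C)C)C(C)C)cc1OCC(Cl)c1cc(CC=C(C)C)c(OC)cc1O[Si](C(C)C)(C(C)C)C(C)C
F8 | step 3 | 1-[2-hydroxy-4-methoxy-5-(prop-2-en-1-yl)phenyl]ethan-1-one | CC(=O)c1cc(CC=C)c(OC)cc1O
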